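Labels: ring A = Ca (CH bearing isopropenyl), Cb and Cc (the two CH2), Cd (C(CH3)OH), Ce (CH bearing the CH2 link). Ring B = B1 (C–CH2 link), B2 (C–OH), B3 (C(CH3)(prenyl)), B4 (C=O), B5 (C–acyl), B6 (C–OH).
Retrosynthetic cuts, in order: B3–prenyl (which rearomatises ring B), Cd–CH3, Ce–CH2 link, Cb–Cc of ring A, and last Ca–Ce.
Enabling feature: Cb–Cc is the only ring A bond whose two carbons carry nothing but hydrogen, and it adjoins Cd, a latent carbonyl carbon. It can therefore be made as the C=C of a cyclopent-2-enone by metathesis of a vinyl group on Ca with a vinyl ketone at Cd, with Ca already configured.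
Forward order: acyclic triene 7; ring A closed (step 5); ring B, built as an aromatic acylphloroglucinol, joined at Ce (step 11); ring A finished (steps 12, 13); ring B unmasked and dearomatised last (steps 14, 16).
Stereochemistry: Ca from an iridium-catalysed allylic substitution; Ce by alkylation anti to isopropenyl; Cd by methyl addition anti to the Ce substituent; the acyl stereocentre from (R)-2-methylbutanoic acid; B3 from a chiral palladium catalyst.

Key step: step 5

Assumption: acid 9 is bought as the single R enantiomer, and the ligand antipode written in step 4 is a working choice whose equally available mirror image would be used if a test run shows the opposite sense of induction. In step 16 both ligand enantiomers are equally available, and one is chosen by a test run to deliver 26.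
Abbreviation: Ar = 2,4,6-tris(methoxymethoxy)-3-methyl-5-[(2R)-2-methylbutanoyl]phenyl.

Step 1
Reactants: 1 methacrolein; 2 triethyl phosphonoacetate
Product: 3 ethyl (2E)-4-methylpenta-2,4-dienoate
Conditions: LiCl, DBU, MeCN, 0 °C to rt
Reagents that add atoms: none
Why: Horner–Wadsworth–Emmons olefination under Masamune–Roush conditions, in which the lithium-chelated stabilised phosphonate adds reversibly and collapses to the E enoate while the mild amine base spares the polymerisable enal.

Step 2
Reactants: 3 ethyl (2E)-4-methylpenta-2,4-dienoate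
Product: 4 (2E)-4-methylpenta-2,4-dien-1-ol
Conditions: iBu2AlH (2.2 equiv), CH2Cl2, −78 to 0 °C; aq. potassium sodium tartrate
Reagents that add atoms: none
Why: 1,2-reduction of a conjugated ester with two equivalents of iBu2AlH stops at the allylic alcohol and leaves the diene and its E geometry untouched.

Step 3
Reactants: 4 (2E)-4-methylpenta-2,4-dien-1-ol
Product: 5 methyl (2E)-4-methylpenta-2,4-dien-1-yl carbonate
Conditions: ClCO2Me, pyridine, CH2Cl2, 0 °C
Reagents that add atoms: methyl chloroformate COC(=O)Cl
Why: O-acylation of a primary allylic alcohol with a chloroformate installs a leaving group that ionises readily on iridium.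

Step 4
Reactants: 5 methyl (2E)-4-methylpenta-2,4-dien-1-yl carbonate; 6 2-(trimethylsilyloxy)buta-1,3-diene
Product: 7 (5R)-5-ethenyl-6-methylhepta-1,6-dien-3-one (5-isopropenylhepta-1,6-dien-3-one)
Conditions: [Ir(cod)Cl]2 (2 mol%), (Ra,Rc,Rc)-(1,1′-binaphthalene-2,2′-diyl) N,N-bis(1-phenylethyl)phosphoramidite (4 mol%), preactivated with n-PrNH2; KF, 18-crown-6, THF, rt
Reagents that add atoms: none
Why: Iridium-catalysed enantioselective allylic substitution with a fluoride-activated silyl enol ether of an α,β-unsaturated ketone, in which the cyclometalated iridium–phosphoramidite complex ionises 5 to an allyl complex that is attacked anti to the metal at its substituted terminus, so the ligand fixes Ca as R, and 6 can react only at its enol-ether CH2 and delivers the vinyl ketone directly.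

Step 5
Reactants: 7 (5R)-5-ethenyl-6-methylhepta-1,6-dien-3-one
Product: 8 (4R)-4-(prop-1-en-2-yl)cyclopent-2-en-1-one
Conditions: RuCl2(H2IMes)(PCy3)(=CHPh) (second-generation Grubbs catalyst, 3 mol%), 1,4-benzoquinone (10 mol%), CH2Cl2 (0.01 M), 40 °C
Reagents that add atoms: none
Why: This is a ring-closing olefin metathesis of a 1,6-dien-3-one, an established entry to cyclopent-2-enones: the benzylidene complex exchanges with the most accessible alkene, the monosubstituted vinyl group on Ca, and the new alkylidene adds to the vinyl ketone through a ruthenacyclobutane whose cycloreversion gives 8 and Ru=CH2, with ethene escaping. Ring A closes in the five-membered mode with both carbons of the new Cb=Cc bond inside the ring. No stereocentre is created, and Ca is carried through because the medium is neutral and 1,4-benzoquinone intercepts ruthenium hydrides that could shift the double bonds into conjugation. The selectivity needed is between two possible five-membered closures onto the vinyl ketone, one through the vinyl group and one through the isopropenyl group, which would give a trisubstituted enone. The substrate decides this kinetically: neither the 1,1-disubstituted isopropenyl group nor the electron-poor enone takes up the carbene readily, the carbene on the vinyl group cannot cyclise onto the isopropenyl group on the same carbon, and the conjugated product is not reopened. High dilution suppresses intermolecular metathesis.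

Step 6
Reactants: 9 (2R)-2-methylbutanoic acid; 10 2-methylbenzene-1,3,5-triol (2-methylphloroglucinol)
Product: 12 (2R)-2-methyl-1-(2,4,6-trihydroxy-3-methylphenyl)butan-1-one, via (2R)-2-methylbutanoyl chloride 11 (not isolated)
Conditions: (COCl)2, DMF (cat.), CH2Cl2, 0 °C to rt; then 10, AlCl3, CH2Cl2–PhNO2, 0 °C to rt; aq. HCl
Reagents that add atoms: none
Why: Friedel–Crafts C-acylation of a phloroglucinol, in which the two free ring positions of 10 are equivalent and the first acyl group deactivates the ring, so one monoketone results, and the base-free chloride formation and low temperature should preserve the α-stereocentre taken from 9.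

Step 7
Reactants: 12 (2R)-2-methyl-1-(2,4,6-trihydroxy-3-methylphenyl)butan-1-one
Product: 14 2,4,6-trihydroxy-3-methyl-5-[(2R)-2-methylbutanoyl]benzaldehyde, via aryl iminium chloride 13 (not isolated)
Conditions: POCl3, DMF, EtOAc, 0 °C to rt; then H2O, 40 °C
Reagents that add atoms: N,N-dimethylformamide CN(C)C=O; water O
Why: Vilsmeier–Haack formylation attacks the only ring C–H left on the still electron-rich triol, and the iminium salt is hydrolysed on work-up.

Step 8
Reactants: 14 2,4,6-trihydroxy-3-methyl-5-[(2R)-2-methylbutanoyl]benzaldehyde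
Product: 15 2,4,6-tris(methoxymethoxy)-3-methyl-5-[(2R)-2-methylbutanoyl]benzaldehyde (ArCHO)
Conditions: NaH (3.1 equiv), MOMCl, DMF, 0 °C
Reagents that add atoms: chloromethyl methyl ether COCCl
Why: Williamson-type O-alkylation, in which the hard chloromethyl ether goes to oxygen rather than ring carbon, sodium phenoxide formation overcomes the hydrogen bonds to the carbonyl groups, and the near-stoichiometric base leaves the ketone α-position alone.

Step 9
Reactants: 15 ArCHO
Product: 16 (2R)-1-[3-(hydroxymethyl)-2,4,6-tris(methoxymethoxy)-5-methylphenyl]-2-methylbutan-1-one (ArCH2OH)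
Conditions: NaBH4, MeOH–THF, 0 °C
Reagents that add atoms: none
Why: Chemoselective borohydride reduction, since the aldehyde reacts far faster than the di-ortho-substituted, α-branched aryl ketone.

Step 10
Reactants: 16 ArCH2OH
Product: 17 (2R)-1-[3-(bromomethyl)-2,4,6-tris(methoxymethoxy)-5-methylphenyl]-2-methylbutan-1-one (ArCH2Br)
Conditions: CBr4, PPh3, CH2Cl2, −20 °C; short filtration, used at once
Reagents that add atoms: tetrabromomethane BrC(Br)(Br)Br
Why: Appel bromination is neutral and spares the acetals, and in the hexasubstituted ring the alkoxy groups are twisted out of conjugation, which should make the benzylic bromide stable enough to handle cold.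

Step 11
Reactants: 8 (4R)-4-(prop-1-en-2-yl)cyclopent-2-en-1-one; 17 ArCH2Br
Product: 19 (4S,5R)-5-(ArCH2)-4-(prop-1-en-2-yl)cyclopent-2-en-1-one, via lithium cross-conjugated enolate 18 (not isolated)
Conditions: LiN(iPr)2 (1.05 equiv), THF, −78 °C, slow addition of 8; then 17, THF, −78 to −40 °C
Reagents that add atoms: none
Why: Kinetic α′-deprotonation of a cyclopent-2-enone with a hindered lithium amide followed by SN2 benzylation, in which the bromide approaches the flat enolate anti to the neighbouring isopropenyl group and so sets Ce trans to Ca, while the low temperature suppresses removal of the doubly allylic Ca–H and hydrogen shifts in the cyclopentadienolate.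

Step 12
Reactants: 19 (4S,5R)-5-(ArCH2)-4-(prop-1-en-2-yl)cyclopent-2-en-1-one
Product: 21 (2R,3S)-2-(ArCH2)-3-(prop-1-en-2-yl)cyclopentan-1-one, via dimethylphenylsilyl enol ether 20 (not isolated)
Conditions: [(Ph3P)CuH]6 (1 mol%), PhMe2SiH (1.5 equiv), toluene, rt; then AcOH–H2O–THF, 0 °C
Reagents that add atoms: none
Why: Copper hydride-catalysed conjugate reduction (1,4-hydrosilylation) delivers hydride to Cb only, leaves the isolated alkene, hindered aryl ketone and acetals alone, and forms the enol silane on the Cd=Cc side, so neither Ca nor Ce is touched.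

Step 13
Reactants: 21 (2R,3S)-2-(ArCH2)-3-(prop-1-en-2-yl)cyclopentan-1-one
Product: 22 (1S,2R,3S)-2-(ArCH2)-1-methyl-3-(prop-1-en-2-yl)cyclopentan-1-ol
Conditions: LaCl3·2LiCl (1 equiv), THF, rt; then MeMgBr, −20 °C; then H2O
Reagents that add atoms: methylmagnesium bromide C[Mg]Br
Why: Lanthanide-assisted Grignard 1,2-addition suppresses enolisation, and the methyl group enters the cyclopentanone on the face anti to the bulky adjacent Ce substituent, placing CH3 cis to isopropenyl and OH cis to the CH2 link (Cd = S), while the di-ortho-substituted aryl ketone is too hindered to compete.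

Step 14
Reactants: 22 (1S,2R,3S)-2-(ArCH2)-1-methyl-3-(prop-1-en-2-yl)cyclopentan-1-ol
Product: 23 (2R)-1-[2,4,6-trihydroxy-3-{[(1R,2S,5S)-2-hydroxy-2-methyl-5-(prop-1-en-2-yl)cyclopentyl]methyl}-5-methylphenyl]-2-methylbutan-1-one
Conditions: p-TsOH·H2O (cat.), MeOH, 40 °C, argon
Reagents that add atoms: none
Why: Acid-catalysed transacetalisation of aryl methoxymethyl ethers with methanol, for which a catalytic sulfonic acid in methanol should be too weak at this temperature to ionise the unactivated tertiary alcohol or protonate the isopropenyl group.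

Step 15
Reactants: 24 3-methylbut-2-en-1-ol (prenol)
Product: 25 methyl 3-methylbut-2-en-1-yl carbonate
Conditions: ClCO2Me, pyridine, CH2Cl2, 0 °C
Reagents that add atoms: methyl chloroformate COC(=O)Cl
Why: O-acylation of a primary allylic alcohol with a chloroformate gives a prenyl donor that releases its own base on ionisation.

Step 16
Reactants: 23 the fully substituted acylphloroglucinol; 25 methyl 3-methylbut-2-en-1-yl carbonate
Product: 26 (6R)-3,5-dihydroxy-4-{[(1R,2S,5S)-2-hydroxy-2-methyl-5-(prop-1-en-2-yl)cyclopentyl]methyl}-6-methyl-2-[(2R)-2-methylbutanoyl]-6-(3-methylbut-2-en-1-yl)cyclohexa-2,4-dien-1-one (target)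
Conditions: Pd2(dba)3·CHCl3 (2.5 mol%), trans-N,N′-bis[2-(diphenylphosphino)benzoyl]cyclohexane-1,2-diamine (7.5 mol%, enantiomer giving 26), 25 (1.0 equiv), CH2Cl2, 0 °C to rt
Reagents that add atoms: none
Why: Proposed new method: the zerovalent palladium–ligand complex ionises 25 to a (1,1-dimethylallyl)palladium cation and, after loss of CO2, methoxide, which removes the most acidic phenol proton (B2–OH, para to the acyl group); the ambident phenolate attacks the unsubstituted allyl terminus through carbon, because O-prenylation is reversible under the catalyst, and it chooses B3 because B1 carries the β-branched cyclopentylmethyl group, while the chiral pocket of the ligand must distinguish the two faces of the flat ring and thereby sets B3 as R under catalyst control; the closest known reactions are the palladium-catalysed asymmetric allylic dearomatisation of substituted naphthols and phenols, the ligand-controlled linear prenylation of oxindoles (Tsuji–Trost type) and the non-asymmetric palladium-catalysed dearomative allylation of acylphloroglucinols.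

Compound list
1 | methacrolein | C=C(C)C=O | starting material
2 | triethyl phosphonoacetate | CCOC(=O)CP(=O)(OCC)OCC | starting material
3 | ethyl (2E)-4-methylpenta-2,4-dienoate | C=C(C)/C=C/C(=O)OCC | intermediate
4 | (2E)-4-methylpenta-2,4-dien-1-ol | C=C(C)/C=C/CO | intermediate
5 | methyl (2E)-4-methylpenta-2,4-dien-1-yl carbonate | C=C(C)/C=C/COC(=O)OC | intermediate
6 | 2-(trimethylsilyloxy)buta-1,3-diene | C=CC(=C)O[Si](C)(C)C | starting material
7 | (5R)-5-ethenyl-6-methylhepta-1,6-dien-3-one | C=CC(=O)C[C@H](C=C)C(C)=C | intermediate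
8 | (4R)-4-(prop-1-en-2-yl)cyclopent-2-en-1-one | C=C(C)[C@H]1C=CC(=O)C1 | intermediate
9 | (2R)-2-methylbutanoic acid | CC[C@@H](C)C(=O)O | starting material
10 | 2-methylbenzene-1,3,5-triol | Cc1c(O)cc(O)cc1O | starting material
11 | (2R)-2-methylbutanoyl chloride (not isolated) | CC[C@@H](C)C(=O)Cl | intermediate
12 | (2R)-2-methyl-1-(2,4,6-trihydroxy-3-methylphenyl)butan-1-one | Cc1c(O)cc(O)c(C(=O)[C@H](C)CC)c1O | intermediate
13 | aryl iminium chloride from 12 (not isolated) | C[N+](C)=Cc1c(O)c(C)c(O)c(C(=O)[C@H](C)CC)c1O.[Cl-] | intermediate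
14 | 2,4,6-trihydroxy-3-methyl-5-[(2R)-2-methylbutanoyl]benzaldehyde | O=Cc1c(O)c(C)c(O)c(C(=O)[C@H](C)CC)c1O | intermediate
15 | 2,4,6-tris(methoxymethoxy)-3-methyl-5-[(2R)-2-methylbutanoyl]benzaldehyde | O=Cc1c(OCOC)c(C)c(OCOC)c(C(=O)[C@H](C)CC)c1OCOC | intermediate
16 | (2R)-1-[3-(hydroxymethyl)-2,4,6-tris(methoxymethoxy)-5-methylphenyl]-2-methylbutan-1-one | OCc1c(OCOC)c(C)c(OCOC)c(C(=O)[C@H](C)CC)c1OCOC | intermediate
17 | (2R)-1-[3-(bromomethyl)-2,4,6-tris(methoxymethoxy)-5-methylphenyl]-2-methylbutan-1-one | BrCc1c(OCOC)c(C)c(OCOC)c(C(=O)[C@H](C)CC)c1OCOC | intermediate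
18 | lithium (S)-4-(prop-1-en-2-yl)cyclopenta-1,4-dien-1-olate, cross-conjugated enolate of 8 (not isolated) | C=C(C)[C@H]1C=CC([O-])=C1.[Li+] | intermediate
19 | (4S,5R)-5-(ArCH2)-4-(prop-1-en-2-yl)cyclopent-2-en-1-one | C=C(C)[C@H]1C=CC(=O)[C@@H]1Cc1c(OCOC)c(C)c(OCOC)c(C(=O)[C@H](C)CC)c1OCOC | intermediate
20 | dimethylphenylsilyl enol ether (Cd=Cc) of 21 (not isolated) | C=C(C)[C@H]1CC=C(O[Si](C)(C)c2ccccc2)[C@@H]1Cc1c(OCOC)c(C)c(OCOC)c(C(=O)[C@H](C)CC)c1OCOC | intermediate
21 | (2R,3S)-2-(ArCH2)-3-(prop-1-en-2-yl)cyclopentan-1-one | C=C(C)[C@H]1CCC(=O)[C@@H]1Cc1c(OCOC)c(C)c(OCOC)c(C(=O)[C@H](C)CC)c1OCOC | intermediate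
22 | (1S,2R,3S)-2-(ArCH2)-1-methyl-3-(prop-1-en-2-yl)cyclopentan-1-ol | C=C(C)[C@H]1CC[C@](C)(O)[C@@H]1Cc1c(OCOC)c(C)c(OCOC)c(C(=O)[C@H](C)CC)c1OCOC | intermediate
23 | (2R)-1-[2,4,6-trihydroxy-3-{[(1R,2S,5S)-2-hydroxy-2-methyl-5-(prop-1-en-2-yl)cyclopentyl]methyl}-5-methylphenyl]-2-methylbutan-1-one | C=C(C)[C@H]1CC[C@](C)(O)[C@@H]1Cc1c(O)c(C)c(O)c(C(=O)[C@H](C)CC)c1O | intermediate
24 | 3-methylbut-2-en-1-ol | CC(C)=CCO | starting material
25 | methyl 3-methylbut-2-en-1-yl carbonate | CC(C)=CCOC(=O)OC | intermediate
26 | (6R)-3,5-dihydroxy-4-{[(1R,2S,5S)-2-hydroxy-2-methyl-5-(prop-1-en-2-yl)cyclopentyl]methyl}-6-methyl-2-[(2R)-2-methylbutanoyl]-6-(3-methylbut-2-en-1-yl)cyclohexa-2,4-dien-1-one | C=C(C)[C@H]1CC[C@](C)(O)[C@@H]1CC1=C(O)[C@@](C)(CC=C(C)C)C(=O)C(C(=O)[C@H](C)CC)=C1O | target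

Total step count: 16.
Longest linear sequence: 10 steps (1–5, 11–14, 16). The ring B branch (6–10, 11–14, 16) is equally long.

Steps most likely to fail

1. Step 16 (new method).
- **What may go wrong:** The catalyst may fail to distinguish the two faces of the planar, locally almost symmetric phenolate. Alkylation may also stray to oxygen, to B1 or to the substituted allyl terminus.
- **Fallback:** This uses known chemistry, sets out from 23 and returns at 26. The classical alkylative dearomatisation of an acylphloroglucinol with prenyl bromide and aqueous KOH at 0 °C is run without chiral control. It should deliver 26 together with the 6S epimer of 26 F1. The two are diastereomers because of the stereocentres in ring A and in the acyl chain, and they are separated by preparative HPLC.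

2. Step 11.
- **What may go wrong:** Benzylation may be too slow, allowing proton transfer between enolate and product, removal of the doubly allylic Ca–H with erosion of configuration, and hydrogen shifts in the cyclopentadienolate on warming. The benzylic bromide may also ionise, or be attacked by its own ortho acetal oxygen, before the enolate reaches it.
- **Fallback:** This sets out from 8 (through enolate 18) and aldehyde 15, omits steps 9, 10 and 12, and returns at 21.
  - Enolate 18 is quenched at −78 °C with 15 in a kinetic aldol addition, much faster than an alkylation and again anti to isopropenyl, to give the aldol adduct F2.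
  - MsCl and Et3N convert F2 into its methanesulfonate F3.
  - DBU eliminates F3 to the cross-conjugated arylmethylidene dienone F4.
  - An excess of [(Ph3P)CuH]6 in wet toluene reduces both conjugated double bonds, passing through the arylmethylidene cyclopentanone F5.
  - The reduction should give 21 mixed with the cis ketone F6. Brief treatment with DBU in toluene equilibrates F6 to the more stable trans ketone 21.

3. Step 13.
- **What may go wrong:** The small methyl nucleophile may show poor facial selectivity on the flexible cyclopentanone. Enolisation may also return starting ketone.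
- **Fallback:** This sets out from 19, replaces steps 12 and 13, and returns at 22.
  - The methyl group is added at the enone oxidation level with the organocerium reagent from MeLi and CeCl3 (THF, −78 °C). This reagent adds 1,2, and it meets a flat ring whose faces differ only through the adjacent Ce substituent, giving the tertiary allylic alcohol F7.
  - The strained cis-disubstituted ring alkene is then saturated with diimide (2-nitrobenzenesulfonyl hydrazide, Et3N). Diimide reduces such alkenes faster than the 1,1-disubstituted isopropenyl group.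

Further compounds
F1 | step 16 | (6S)-epimer of 26 | C=C(C)[C@H]1CC[C@](C)(O)[C@@H]1CC1=C(O)[C@](C)(CC=C(C)C)C(=O)C(C(=O)[C@H](C)CC)=C1O
F2 | step 11 | (4S,5S)-5-[Ar(hydroxy)methyl]-4-(prop-1-en-2-yl)cyclopent-2-en-1-one, carbinol carbon undefined | C=C(C)[C@H]1C=CC(=O)[C@@H]1C(O)c1c(OCOC)c(C)c(OCOC)c(C(=O)[C@H](C)CC)c1OCOC
F3 | step 11 | methanesulfonate of F2 | C=C(C)[C@H]1C=CC(=O)[C@@H]1C(OS(C)(=O)=O)c1c(OCOC)c(C)c(OCOC)c(C(=O)[C@H](C)CC)c1OCOC
F4 | step 11 | (4R)-5-(Ar-methylidene)-4-(prop-1-en-2-yl)cyclopent-2-en-1-one, alkene geometry undefined | C=C(C)[C@H]1C=CC(=O)C1=Cc1c(OCOC)c(C)c(OCOC)c(C(=O)[C@H](C)CC)c1OCOC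
F5 | step 11 | (3R)-2-(Ar-methylidene)-3-(prop-1-en-2-yl)cyclopentan-1-one, alkene geometry undefined | C=C(C)[C@H]1CCC(=O)C1=Cc1c(OCOC)c(C)c(OCOC)c(C(=O)[C@H](C)CC)c1OCOC
F6 | step 11 | (2S,3S)-2-(ArCH2)-3-(prop-1-en-2-yl)cyclopentan-1-one, cis epimer of 21 | C=C(C)[C@H]1CCC(=O)[C@H]1Cc1c(OCOC)c(C)c(OCOC)c(C(=O)[C@H](C)CC)c1OCOC
F7 | step 13 | (1S,4S,5R)-5-(ArCH2)-1-methyl-4-(prop-1-en-2-yl)cyclopent-2-en-1-ol | C=C(C)[C@H]1C=C[C@](C)(O)[C@@H]1Cc1c(OCOC)c(C)c(OCOC)c(C(=O)[C@H](C)CC)c1OCOC
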